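**Retrosynthetic overview**

- The route rests on the hexasubstituted benzene ring C1–C6, read as three two-carbon units: C2–C3 and C4–C5 each pair one bromine-bearing carbon with one oxygen-bearing carbon, and C6–C1 pairs a bromine-bearing carbon with the carbon carrying CH2SO2Me.
- The catechol (C3–OH, C4–OH) is freed last from an ethylene-bridged 1,4-benzodioxine. The bromines at C2 and C5 replace trimethylsilyl groups by ipso-substitution, and the bromine at C6 replaces the one remaining ring hydrogen.
- The silylated benzodioxine is cut at C3–C4, C1–C2 and C5–C6 into 1,2-bis[(trimethylsilyl)ethynyloxy]ethane and methyl propargyl sulfone, joined by a cobalt-mediated [2+2+2] cycloaddition. The dioxane ring closes first (C3–C4, at the metallacycle stage), the benzene ring second.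
- The diyne comes from ethylene glycol diformate by dichloromethylenation and then n-butyllithium/chlorotrimethylsilane. The sulfone comes from propargyl bromide and sodium methanesulfinate.

Key step: step 4

Remark: the target has no stereocenter; the tether is brought in as the diformate, not the free diol, because alkoxide-based vinylation of a 1,2-diol risks ring closure onto the first vinyl ether, and the ynol ether units are assumed to tolerate 60 °C.

**Route**

Step 1
Reactants: 1 ethane-1,2-diyl diformate (ethylene glycol diformate)
Product: 2 1,2-bis[(2,2-dichloroethenyl)oxy]ethane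
Conditions: PPh3 (7 equiv), CCl4 (excess), THF, 60 °C
Reagents that add atoms: carbon tetrachloride, ClC(Cl)(Cl)Cl
Why: Wittig-type dichloromethylenation, in which PPh3 and CCl4 generate Ph3P=CCl2 that olefinates the aldehyde-like formate carbonyls to 2,2-dichlorovinyl ethers under non-basic conditions, so the two-carbon tether cannot cyclize through an alkoxide.

Step 2
Reactants: 2 1,2-bis[(2,2-dichloroethenyl)oxy]ethane
Product: 5 1,2-bis[(trimethylsilyl)ethynyloxy]ethane, via bis(chloroalkynyl) ether 3 (not isolated), via dilithio bis(acetylide) 4 (not isolated)
Conditions: n-BuLi (4.4 equiv), THF, −78 → −40 °C; TMSCl (2.6 equiv), −78 °C → rt; aq. NaHCO3 work-up, bulb-to-bulb distillation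
Reagents that add atoms: chlorotrimethylsilane, C[Si](C)(C)Cl
Why: This is the established dichlorovinyl ether route to alkynyl ethers: n-butyllithium removes HCl from each arm to give the chloroalkynyl ether 3, chlorine–lithium exchange gives the lithium alkoxyacetylide 4, and chlorotrimethylsilane silylates it on carbon.

Step 3
Reactants: 6 propargyl bromide (3-bromoprop-1-yne); 7 sodium methanesulfinate
Product: 8 methyl propargyl sulfone (3-(methylsulfonyl)prop-1-yne)
Conditions: DMF, 0 °C → rt, no added base
Reagents that add atoms: none
Why: SN2 S-alkylation of the sulfinate at the propargylic bromide gives the sulfone, and the absence of external base should keep propargyl-to-allenyl isomerization down.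

Step 4
Reactants: 5 1,2-bis[(trimethylsilyl)ethynyloxy]ethane; 8 methyl propargyl sulfone
Product: 9 6-(methylsulfonylmethyl)-5,8-bis(trimethylsilyl)-2,3-dihydro-1,4-benzodioxine
Conditions: CpCo(CO)2 (Cp = cyclopentadienyl, 20 mol %), 5 and 8 (2 equiv) added slowly, degassed THF, visible-light irradiation, 60 °C
Reagents that add atoms: none
Why: Proposed new method: after light-induced loss of CO, the CpCo fragment (monovalent cobalt) binds both alkynes of 5 and couples them oxidatively to a cobaltacyclopentadiene of trivalent cobalt, and insertion of the alkyne of 8 followed by reductive elimination completes a [2+2+2] cycloaddition. The closest known reaction type is the CpCo(CO)2-mediated cocyclization of silyl-terminated alpha,omega-diynes with monoalkynes to fused benzenes, together with metal-catalysed cycloadditions of alkoxy(silyl)alkynes; an oxygen-tethered bis(silyl ynol ether) as the diyne partner is without precedent. The dioxane ring closes in the oxidative coupling, by intramolecular C–C bond formation between the two oxygen-bearing alkyne carbons held together by the O–CH2CH2–O tether (C3–C4 of the target), with the bulky silyl groups next to cobalt; the benzene ring closes when the two silicon-bearing carbons bond to the two carbons of 8 (C1–C2 and C5–C6). No stereocenter is formed. The step needs chemoselectivity for the cross product: the trimethylsilyl termini suppress self-trimerization of 5, slow addition keeps 8 from trimerizing with itself, and the symmetry of 5 means both orientations of 8 give the same arene, so no regiocontrol is required. The temperature stays below the range where ynol ethers lose silylketene by retro-ene fragmentation, and the base-free medium keeps 8 from isomerizing to the allenyl sulfone.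

Step 5
Reactants: 9 6-(methylsulfonylmethyl)-5,8-bis(trimethylsilyl)-2,3-dihydro-1,4-benzodioxine
Product: 11 5,6,8-tribromo-7-(methylsulfonylmethyl)-2,3-dihydro-1,4-benzodioxine, via 5,8-dibromo benzodioxine 10 (not isolated)
Conditions: Br2 (2.1 equiv), CH2Cl2, −20 → 0 °C, dark; then Br2 (1.5 equiv), FeBr3 (5 mol %), rt
Reagents that add atoms: bromine, BrBr
Why: Electrophilic ipso-bromodesilylation (the arenium ion stabilised by the β-silyl group and the ortho oxygen loses the silyl group to bromide) should replace both silyl groups first, and ordinary electrophilic aromatic bromination then takes the last C–H, which is para to an ether oxygen; every free ring position ends as C–Br, so no regiochemical choice arises.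

Step 6
Reactants: 11 5,6,8-tribromo-7-(methylsulfonylmethyl)-2,3-dihydro-1,4-benzodioxine
Product: 13 3,4,6-tribromo-5-(methylsulfonylmethyl)benzene-1,2-diol, via cyclic bromoborate 12 (not isolated)
Conditions: BBr3 (4 equiv), CH2Cl2, −78 °C → rt; then H2O, 0 °C
Reagents that add atoms: none
Why: Lewis acid-mediated aryl alkyl ether cleavage, in which BBr3 coordinates each dioxane oxygen and bromide opens the O–CH2 bonds by SN2, releasing 1,2-dibromoethane and leaving the catechol as its cyclic bromoborate 12, which water hydrolyses; the sulfone and the aryl bromides are inert to BBr3.

**Compound list**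

1 | ethane-1,2-diyl diformate (ethylene glycol diformate) | O=COCCOC=O | starting material
2 | 1,2-bis[(2,2-dichloroethenyl)oxy]ethane | ClC(Cl)=COCCOC=C(Cl)Cl | intermediate
3 | 1,2-bis(chloroethynyloxy)ethane (formed in the flask, not isolated) | ClC#COCCOC#CCl | intermediate
4 | 1,2-bis(lithioethynyloxy)ethane (formed in the flask, not isolated) | [Li]C#COCCOC#C[Li] | intermediate
5 | 1,2-bis[(trimethylsilyl)ethynyloxy]ethane | C[Si](C)(C)C#COCCOC#C[Si](C)(C)C | intermediate
6 | propargyl bromide (3-bromoprop-1-yne) | C#CCBr | starting material
7 | sodium methanesulfinate | CS(=O)[O-].[Na+] | starting material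
8 | methyl propargyl sulfone (3-(methylsulfonyl)prop-1-yne) | C#CCS(C)(=O)=O | intermediate
9 | 6-(methylsulfonylmethyl)-5,8-bis(trimethylsilyl)-2,3-dihydro-1,4-benzodioxine | CS(=O)(=O)Cc1cc([Si](C)(C)C)c2OCCOc2c1[Si](C)(C)C | intermediate
10 | 5,8-dibromo-6-(methylsulfonylmethyl)-2,3-dihydro-1,4-benzodioxine (formed in the flask, not isolated) | CS(=O)(=O)Cc1cc(Br)c2OCCOc2c1Br | intermediate
11 | 5,6,8-tribromo-7-(methylsulfonylmethyl)-2,3-dihydro-1,4-benzodioxine | CS(=O)(=O)Cc1c(Br)c(Br)c2OCCOc2c1Br | intermediate
12 | 2,4,5,7-tetrabromo-6-(methylsulfonylmethyl)-1,3,2-benzodioxaborole (formed in the flask, not isolated) | CS(=O)(=O)Cc1c(Br)c(Br)c2OB(Br)Oc2c1Br | intermediate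
13 | 3,4,6-tribromo-5-(methylsulfonylmethyl)benzene-1,2-diol | CS(=O)(=O)Cc1c(Br)c(O)c(O)c(Br)c1Br | target

**Step count**

Total steps: 6. Longest linear sequence: 5 steps (steps 1, 2, 4, 5, 6); step 3 is a one-step side branch that joins at step 4.

**Steps most likely to fail**

Step 4 (proposed new method). The cocyclization may be lost to self-trimerization of the terminal alkyne, to retro-ene fragmentation of the ynol ethers, or to trapping of cobalt as an unreactive cyclobutadiene complex. The fallback uses known chemistry and builds the substitution pattern on a preformed benzene ring. It sets out from sodium methanesulfinate 7, which is S-alkylated with purchased 4-(chloromethyl)-1,2-dimethoxybenzene F1 (DMF, 60 °C) to give 1,2-dimethoxy-4-(methylsulfonylmethyl)benzene F2. BBr3 (CH2Cl2, −78 °C → rt) demethylates this to 4-(methylsulfonylmethyl)benzene-1,2-diol F3. Excess Br2 in AcOH then fills the three free positions of the activated catechol, and the sequence comes back to the route at the target 13.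

Step 2. Elimination and chlorine–lithium exchange may stay incomplete on one arm, the dilithio species 4 may aggregate and be only partly captured, or the silyl ynol ether may hydrolyse during isolation. The fallback separates acetylene formation from silylation and changes the metal. It sets out from 2, which is treated with n-BuLi (THF, −78 → −40 °C) and quenched with MeOH at −78 °C to give the parent 1,2-bis(ethynyloxy)ethane F4, purified by distillation. EtMgBr (THF, 0 °C) converts this into 1,2-bis[(bromomagnesioethynyl)oxy]ethane F5, and chlorotrimethylsilane silylates it, returning to the route at 5.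

Step 5. The last C–H bromination may stall on the twice-brominated, crowded and deactivated ring, or prolonged exposure to Br2 and HBr may begin to open the dioxane and give mixtures of incompletely substituted material. The fallback moves the final bromination to the free catechol, which is much more reactive. It sets out from 10, isolated after the first stage (2.1 equiv Br2, 0 °C). BBr3 (CH2Cl2, −78 °C → rt) cleaves the ethylene bridge to give 3,6-dibromo-4-(methylsulfonylmethyl)benzene-1,2-diol F6. Br2 in AcOH at rt then brominates the one open position, para to a hydroxyl, and the sequence comes back to the route at 13.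

**Further compounds**

F1 | step 4 | 4-(chloromethyl)-1,2-dimethoxybenzene | COc1ccc(CCl)cc1OC
F2 | step 4 | 1,2-dimethoxy-4-(methylsulfonylmethyl)benzene | COc1ccc(CS(C)(=O)=O)cc1OC
F3 | step 4 | 4-(methylsulfonylmethyl)benzene-1,2-diol | CS(=O)(=O)Cc1ccc(O)c(O)c1
F4 | step 2 | 1,2-bis(ethynyloxy)ethane | C#COCCOC#C
F5 | step 2 | 1,2-bis[(bromomagnesioethynyl)oxy]ethane | Br[Mg]C#COCCOC#C[Mg]Br
F6 | step 5 | 3,6-dibromo-4-(methylsulfonylmethyl)benzene-1,2-diol | CS(=O)(=O)Cc1cc(Br)c(O)c(O)c1Br
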